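## Structural features

Monotesone A, compound 21, is a flavanone in which the phloroglucinol-type benzo ring A is fused along C4a–C8a to the dihydropyranone ring C, and the catechol-type ring B is attached to C2 through C1'. Ring A carries free hydroxyls at C5 and C7, O1 on C8a and the C4 ketone on C4a; ring B carries a free hydroxyl at C3' and a prenyl (3-methylbut-2-en-1-yl) ether at O4'. C2 is the only stereocenter, has the S configuration (O1 > C1' > C3 > H) and has no stereogenic neighbour, so only absolute control is required. Two groups are fragile: the aryl prenyl ether, which ionises under protic or strong Lewis acid and does not survive hydrogenolysis, and the C2–O1 bond, which is benzylic to an electron-rich ring and β to the ketone, so that acid can ionise it and base can open it by E1cB to the 2'-hydroxychalcone with loss of configuration. The real difficulty is therefore to set C2 in a way that no later step can undo, and to unmask three phenols at the end without touching the prenyl ether or ring C. The key step exploits the way ring C is attached to ring A, through O1 at C8a and through C4 at the neighbouring C4a, with the C5 oxygen beside C4a: this is the polarity pattern of a 3-alkoxyaryne, which accepts a nucleophile at the carbon remote from the alkoxy group (C8a) and an electrophile at the carbon next to it (C4a). The structures of the two annulation partners and of the annulation product were examined atom by atom and need no correction: in 16 the silicon sits between the triflate and one acetal oxygen, and 6 and 19 are both S for the same spatial arrangement, because the aryl group outranks the methylene carbon in each.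

## Logic of the disconnections

21 to 19. No skeletal bond is cut; the O–H bonds at O5, O7 and O3' are exchanged for O–CH2OCH3 bonds. Free phenols would be deprotonated by fluoride and arylated in the ring-forming step, so the gain is a substrate without an acidic proton. The forward step must cleave three acetals without protic acid, so that the prenyl ether and the C2–O1 bond stay intact.

19 to 7 and 16. The cuts are O1–C8a and C4–C4a, the two bonds that join ring C to ring A. Cutting here leaves the stereocenter in an open-chain β-oxygenated ester and turns ring A into 17, which already carries both oxygens. The gain is full convergence: two fragments of similar size and no ring left to build. The forward step demands addition of the oxygen of 18 at the aryne carbon remote from the C5 oxygen, acylation of the resulting aryl anion faster than its protonation, and a medium that neither fragments 18 nor opens 19.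

7 to 6 to 5. First the O–Si bond is cut, then the C–H bond of the carbinol carbon, so the stereocenter is traced back to a prochiral aryl ketone. Reduction is preferred to a C–C bond-forming aldol because its facial preference is predictable and no C–O bond is made at a cation-prone benzylic centre. The forward step must be reagent-controlled, since there is no resident stereocenter, and must spare the trisubstituted olefin and the acetal.

5 to 4. The bond between the methylene carbon and the ester carbonyl is cut, which leads to an aryl methyl ketone and a one-carbon carbonate electrophile. The forward step needs a base that tolerates both aryl ethers.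

4 to 3 to 1 and 2. The two ether O–CH2 bonds on ring B are cut, the acetal first and the prenyl ether last, which leads to commercial 1 and 2. The demand is mono-alkylation at the 4-hydroxyl, which its higher acidity (para to the acyl group) should provide.

16 to 14 to 10 to 9 to 8. The cuts are the O–S bond of the triflate, the C–Si bond ortho to it, the carbamate C–O bond and two acetal O–CH2 bonds, down to the symmetrical triol 8. The carbamate serves twice: it differentiates one oxygen and it directs the silylation. The demands are lithiation beside the carbamate and not between the two acetals, and acceptance of a statistical double protection at the first step of this branch.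

## Other disconnections considered

Alternative 1: The cut runs through C3–C4 and O1–C2 and divides ring C into three parts. These are 2-hydroxy-4,6-bis(tert-butyldimethylsilyloxy)benzaldehyde A1 as the ring-A component, 1-(benzyloxy)-2-(tert-butyldimethylsilyloxy)-4-vinylbenzene A2 as the ring-B styrene and trimethyl orthoformate A3 as the source of the C4 substituent.

Forward key step: a chiral N-triflyl phosphoramide would condense A1 with A3 to a cationic heterodiene that bears a methoxy group on the future C4 and is paired with the chiral anion. Inverse-demand (4+2) cycloaddition of this species with A2 would form C3–C4 and O1–C2 and give the 2,4-cis flavan (2S,4S)-4'-(benzyloxy)-4-methoxy-5,7,3'-tris(tert-butyldimethylsilyloxy)flavan A4 in one operation.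

In its favour:
- Ring C and C2 would arise in a single catalytic enantioselective event from achiral parts.
- The silyl ethers could later be removed with buffered fluoride, which is gentler towards a prenyl ether than any acetal cleavage. On this point the alternative is the better plan.

Against it here:
- Both partners are very electron-rich, so the cation is stabilised and only loosely paired with the anion, and A2 is prone to cationic oligomerisation.
- The strong acid excludes a prenyl ether and endangers aryl silyl ethers. Hence the benzyl ether, which would later have to be exchanged by hydrogenolysis and alkylation with 2 on a base-sensitive flavanone.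
- C4 arrives as a methyl ether. A4 would have to be hydrolysed and oxidised to (S)-4'-(benzyloxy)-5,7,3'-tris(tert-butyldimethylsilyloxy)flavanone A5 before the end game, and the C4 stereocenter would be made only to be destroyed.

Comparison: On structure the two plans are equal, since both are convergent and form two bonds of ring C in a formal (4+2) event. On mechanism the alternative rests on the better-founded reaction class, whereas the chosen annulation is new. The chosen plan, however, delivers C4 at the ketone level and sets C2 by a more predictable reaction. On step economy about five operations would follow A4 against one after 19, so the chosen plan is shorter.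

Alternative 2: The cut runs through C4–C4a, C3–C4 and O1–C2. The parts are 2-iodo-3,5-bis(methoxymethoxy)phenol A6 for ring A, 1-(benzyloxy)-4-ethynyl-2-(methoxymethoxy)benzene A7 for ring B with C2 and C3, and carbon monoxide A8 for C4.

Forward key step: with PdCl2(PPh3)2 in diethylamine, the zerovalent palladium formed in the flask would add oxidatively to A6 and insert A8. Acyl–alkynyl coupling with A7 and conjugate closure by the phenol in the same pot would give the flavone 4'-(benzyloxy)-5,7,3'-tris(methoxymethoxy)flavone A9. An enantioselective 1,4-reduction of A9 would then have to give (S)-4'-(benzyloxy)-5,7,3'-tris(methoxymethoxy)flavanone A10, and exchange of benzyl for prenyl on A10 would converge on 19.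

In its favour:
- The flavone-forming step belongs to an established reaction class and makes three bonds from simple parts; in precedent the alternative is the better of the two.
- A6 is a ring-A building block of the same kind and effort as 16, so the two plans are equal there.

Against it here:
- C2 would depend on conjugate reduction of a doubly donor-substituted vinylogous ester. It is a poor hydride acceptor, 1,2-reduction competes, and the metal enolate formed has the ring oxygen as a β-leaving group, so ring opening is built into the mechanism.
- The di-ortho-substituted, electron-rich iodide A6 should carbonylate slowly, so direct alkynylation by A7 and closure to a five-membered ring would compete.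
- Hydrogenolysis of the benzyl ether on a flavanone risks reduction at C4 and cleavage of the benzylic C2–O1 bond.

Comparison: On structure the alternative makes one more bond in its key step but no stereocenter. On mechanism the chosen plan sets C2 on an open-chain ketone and carries it through a step that never touches the C2–O bond, whereas the alternative sets it on the least cooperative substrate. On step economy the two are about equal, roughly twelve steps against eleven with the same final deprotection.

Alternative 3: The cut runs through C2–C3 and the O1–C8a bond of a monocyclic pyranone, and ring A is added later. The parts are 3-(tert-butyldimethylsilyloxy)-4-(prenyloxy)benzaldehyde A11 as the heterodienophile and (E)-1-methoxy-3-(trimethylsilyloxy)buta-1,3-diene A12 as the four-carbon diene.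

Forward key step: Ti(OiPr)4 with BINOL of the required hand would activate A11, and A12 would add to the Si face of the aldehyde. Acid work-up would close the ring with loss of methanol and give (S)-2-[3-(tert-butyldimethylsilyloxy)-4-(prenyloxy)phenyl]-2,3-dihydro-4H-pyran-4-one A13 with C2 set.

In its favour:
- This catalytic asymmetric hetero-Diels–Alder reaction of aromatic aldehydes is well established.
- It would reach a compound containing C2 in about three steps from commercial material, one fewer than the four steps to 6; on this point the alternative is the better plan.
- The prenyl ether is present from the start in both plans, and C2 is set by catalyst control at the ring-B carbonyl carbon in both, so the plans are equal on these points.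

Against it here:
- The harder half is left for later: ring A, with two oxygens in fixed positions, would have to be annulated onto the enol-ether double bond of A13 (the future C4a=C8a).
- That needs α-functionalisation, a dioxygenated four-carbon partner, regiocontrol and aromatisation, probably five or more steps, on a compound whose C2–O bond is vinylogous to the ketone.
- The acid that closes the pyranone meets the prenyl and silyl ethers, and the electron-rich aldehyde A11 should react slowly with A12.

Comparison: On structure the alternative is linear and builds ring A piece by piece, whereas the chosen plan brings it in whole. On mechanism the two are equal in how C2 is controlled, and the alternative has the better precedent for its key step. On step economy the alternative is clearly longer.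

Key step: step 10

Remark: prenyl stands for 3-methylbut-2-en-1-yl and MOM for methoxymethyl. The carbinol is set by ketone reduction starting from commercial 3',4'-dihydroxyacetophenone. The hydroxy ester 6 enters the annulation as its trimethylsilyl ether 7 (same skeleton), so that the alkoxide is released by fluoride in a flask free of O–H bonds.

## Route

Step 1
Reactants: 1 3',4'-dihydroxyacetophenone; 2 prenyl bromide (1-bromo-3-methylbut-2-ene)
Product: 3 1-[3-hydroxy-4-(prenyloxy)phenyl]ethan-1-one
Conditions: Li2CO3, DMF, 50 °C
Reagents that add atoms: none
Why: Williamson etherification under weak-base control: the 4-hydroxyl, para to the acetyl group, is the more acidic phenol, so Li2CO3 should ionise it selectively and SN2 alkylation by the allylic bromide should stop at the mono-ether.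

Step 2
Reactants: 3 1-[3-hydroxy-4-(prenyloxy)phenyl]ethan-1-one
Product: 4 1-[3-(methoxymethoxy)-4-(prenyloxy)phenyl]ethan-1-one
Conditions: MOMCl, iPr2NEt, CH2Cl2, 0 °C to rt
Reagents that add atoms: chloromethyl methyl ether (MOMCl), COCCl
Why: O-alkylation of the remaining phenol to a mixed acetal (MOM protection); the acetal withstands NaH, transfer hydrogenation and fluoride and masks the phenol that would otherwise add to the aryne in step 10.

Step 3
Reactants: 4 1-[3-(methoxymethoxy)-4-(prenyloxy)phenyl]ethan-1-one
Product: 5 methyl 3-[3-(methoxymethoxy)-4-(prenyloxy)phenyl]-3-oxopropanoate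
Conditions: NaH, (MeO)2CO, THF, reflux; aq. NH4Cl
Reagents that add atoms: dimethyl carbonate, COC(=O)OC
Why: Crossed Claisen condensation of the ketone enolate with a non-enolisable carbonate; deprotonation of the β-keto ester product drives the equilibrium, and neither the acetal nor the prenyl ether reacts with NaH.

Step 4
Reactants: 5 methyl 3-[3-(methoxymethoxy)-4-(prenyloxy)phenyl]-3-oxopropanoate
Product: 6 methyl (S)-3-hydroxy-3-[3-(methoxymethoxy)-4-(prenyloxy)phenyl]propanoate
Conditions: RuCl[(S,S)-TsDPEN](p-cymene) (1 mol %), HCO2H/Et3N (5:2), DMF, 30 °C
Reagents that add atoms: none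
Why: Noyori asymmetric transfer hydrogenation of an aryl β-keto ester. In RuH[(S,S)-TsDPEN](p-cymene), formed from the precatalyst and formate, the aryl ring of the ketone lies under the η6-arene (C–H/π contact), so hydride and proton should be delivered in concert to the Re face and set the S carbinol, as with simple aryl ketones. The outer-sphere mechanism leaves the trisubstituted olefin alone and the amine-buffered medium should spare the acetal.

Step 5
Reactants: 6 methyl (S)-3-hydroxy-3-[3-(methoxymethoxy)-4-(prenyloxy)phenyl]propanoate
Product: 7 methyl (S)-3-[3-(methoxymethoxy)-4-(prenyloxy)phenyl]-3-(trimethylsilyloxy)propanoate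
Conditions: TMSCl, imidazole, CH2Cl2, 0 °C; chromatography on Et3N-deactivated silica
Reagents that add atoms: chlorotrimethylsilane, C[Si](C)(C)Cl
Why: Silylation of a secondary alcohol; the silyl ether removes the only O–H proton of the annulation substrate and serves as the latent alkoxide that fluoride releases in step 10, and the stereocenter is not involved.

Step 6
Reactants: 8 phloroglucinol
Product: 9 3,5-bis(methoxymethoxy)phenol
Conditions: MOMCl (2 equiv), iPr2NEt, DMF, 0 °C to rt; separation from mono- and tris-ethers
Reagents that add atoms: chloromethyl methyl ether (MOMCl), COCCl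
Why: Statistical double acetalisation of a threefold-symmetric triol; the modest selectivity is accepted because 8 is cheap, the mono- and tris-ethers are separable and the loss falls on the first step of the short branch.

Step 7
Reactants: 9 3,5-bis(methoxymethoxy)phenol
Product: 10 3,5-bis(methoxymethoxy)phenyl N-isopropylcarbamate
Conditions: iPrNCO, Et3N (cat.), CH2Cl2, rt
Reagents that add atoms: isopropyl isocyanate, CC(C)N=C=O
Why: Amine-catalysed addition of the phenol to the isocyanate (carbamoylation); once N-silylated the carbamate becomes a strong ortho-director, and being N-monosubstituted it can later be removed by mild base.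

Step 8
Reactants: 10 3,5-bis(methoxymethoxy)phenyl N-isopropylcarbamate
Product: 14 3,5-bis(methoxymethoxy)-2-(trimethylsilyl)phenyl N-isopropylcarbamate, via N-silyl carbamate 11 (not isolated), via aryllithium 12 (not isolated), via N-silyl C-silyl carbamate 13 (not isolated)
Conditions: TBSOTf, TMEDA, Et2O, 0 °C to rt; n-BuLi (2.2 equiv), TMEDA, −78 °C; TMSCl, −78 °C to rt; aq. NH4Cl
Reagents that add atoms: chlorotrimethylsilane, C[Si](C)(C)Cl
Why: Directed ortho-metalation. Transient N-silylation turns the carbamate into a tertiary, non-acidic director, and n-BuLi/TMEDA should lithiate C2, flanked by the carbamate (the strongest oxygen-based director) and one MOM ether, in preference to C4 between the two MOM ethers. The aryllithium is trapped by TMSCl at low temperature before an anionic Fries shift can occur, and the N–Si bond is hydrolysed on work-up.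

Step 9
Reactants: 14 3,5-bis(methoxymethoxy)-2-(trimethylsilyl)phenyl N-isopropylcarbamate
Product: 16 3,5-bis(methoxymethoxy)-2-(trimethylsilyl)phenyl trifluoromethanesulfonate, via 2-silylphenol 15 (not isolated)
Conditions: DBU, Et2NH, MeCN, 40 °C; then PhNTf2, rt
Reagents that add atoms: N-phenylbis(trifluoromethanesulfonimide) (PhNTf2), O=S(=O)(N(c1ccccc1)S(=O)(=O)C(F)(F)F)C(F)(F)F
Why: E1cB cleavage of the N-monosubstituted carbamate (the isocyanate set free is scavenged by Et2NH as a urea), then O-sulfonylation of the hindered phenoxide in the same flask by a mild triflyl donor; no stage is acidic, so the acetals and the C–Si bond should survive.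

Step 10
Reactants: 7 methyl (S)-3-[3-(methoxymethoxy)-4-(prenyloxy)phenyl]-3-(trimethylsilyloxy)propanoate; 16 3,5-bis(methoxymethoxy)-2-(trimethylsilyl)phenyl trifluoromethanesulfonate
Product: 19 (S)-5,7-bis(methoxymethoxy)-2-[3-(methoxymethoxy)-4-(prenyloxy)phenyl]chroman-4-one, via 3,5-bis(methoxymethoxy)benzyne 17 (not isolated), via caesium alkoxide 18 (not isolated)
Conditions: CsF (3 equiv), 18-crown-6 (0.5 equiv), THF, rt; 7 and 16 (1.5 equiv) added together by syringe pump; pH 7 phosphate buffer
Reagents that add atoms: none
Why: Proposed new method: fluoride, and later the methoxide that the annulation itself releases, strips the O-silyl group from 7 to give alkoxide 18 in a medium free of O–H bonds, while fluoride-induced 1,2-elimination of 16 gives aryne 17. Alkoxide 18 adds to the aryne carbon remote from the flanking alkoxy group (future C8a), because that group distorts the triple bond and inductively stabilises the negative charge that develops on the carbon beside it (future C4a). The carbanion and the ester carbon are the two ends of a six-atom chain, so ring C closes by 6-exo-trig addition to the ester and the tetrahedral intermediate collapses with loss of methoxide to the ketone; the step is thus a formal (4+2) annulation that forms O1–C8a and C4–C4a. The closest known reaction types are the fluoride-mediated annulation of arynes with salicylate esters to xanthones and the aryne route from unsaturated carboxylic acids to chroman-4-ones; an aliphatic, enolisable β-oxygenated ester has not been shown in this role. No stereocenter is created, and since the C2–O bond is never broken the S configuration set in step 4 passes into 19 unchanged. Two selectivities are needed: the regiochemistry of the aryne addition, secured by the alkoxy group next to the triple bond, and acylation of the aryl anion in preference to its protonation, secured by the six-membered tether, by the silyl ether in place of a free hydroxyl and by slow release of both partners. The expelled methoxide should be captured at silicon, which unmasks the next molecule of 7 and keeps the medium only weakly basic, to the benefit of the base-sensitive product.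

Step 11
Reactants: 19 (S)-5,7-bis(methoxymethoxy)-2-[3-(methoxymethoxy)-4-(prenyloxy)phenyl]chroman-4-one
Product: 21 (S)-5,7-dihydroxy-2-[3-hydroxy-4-(prenyloxy)phenyl]chroman-4-one (monotesone A), via tris(trimethylsilyl) ether 20 (not isolated)
Conditions: TMSOTf (6 equiv), 2,2'-bipyridyl (9 equiv), MeCN, 0 °C to rt; then H2O, rt
Reagents that add atoms: none
Why: Non-protic cleavage of aryl MOM ethers. The silyl triflate, tempered as its bipyridyl adduct, activates each acetal, the methoxymethyl unit passes to bipyridyl as a pyridinium salt and the phenols are left as silyl ethers in 20, which water then hydrolyses. Since no free protic acid and only a weak base are present, the prenyl ether should not ionise and C3 should not enolise, so C2 stays untouched.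

## Compound list

1 | 3',4'-dihydroxyacetophenone | CC(=O)c1ccc(O)c(O)c1 | starting material
2 | prenyl bromide (1-bromo-3-methylbut-2-ene) | CC(C)=CCBr | starting material
3 | 1-[3-hydroxy-4-(prenyloxy)phenyl]ethan-1-one | CC(C)=CCOc1ccc(C(C)=O)cc1O | intermediate
4 | 1-[3-(methoxymethoxy)-4-(prenyloxy)phenyl]ethan-1-one | CC(C)=CCOc1ccc(C(C)=O)cc1OCOC | intermediate
5 | methyl 3-[3-(methoxymethoxy)-4-(prenyloxy)phenyl]-3-oxopropanoate | CC(C)=CCOc1ccc(C(=O)CC(=O)OC)cc1OCOC | intermediate
6 | methyl (S)-3-hydroxy-3-[3-(methoxymethoxy)-4-(prenyloxy)phenyl]propanoate | CC(C)=CCOc1ccc([C@@H](O)CC(=O)OC)cc1OCOC | intermediate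
7 | methyl (S)-3-[3-(methoxymethoxy)-4-(prenyloxy)phenyl]-3-(trimethylsilyloxy)propanoate | CC(C)=CCOc1ccc([C@@H](O[Si](C)(C)C)CC(=O)OC)cc1OCOC | intermediate
8 | phloroglucinol | Oc1cc(O)cc(O)c1 | starting material
9 | 3,5-bis(methoxymethoxy)phenol | COCOc1cc(O)cc(OCOC)c1 | intermediate
10 | 3,5-bis(methoxymethoxy)phenyl N-isopropylcarbamate | COCOc1cc(OCOC)cc(OC(=O)NC(C)C)c1 | intermediate
11 | 3,5-bis(methoxymethoxy)phenyl N-(tert-butyldimethylsilyl)-N-isopropylcarbamate (formed in the flask) | COCOc1cc(OCOC)cc(OC(=O)N(C(C)C)[Si](C)(C)C(C)(C)C)c1 | intermediate
12 | 2-lithio derivative of 11 (formed in the flask) | COCOc1cc(OCOC)c([Li])c(OC(=O)N(C(C)C)[Si](C)(C)C(C)(C)C)c1 | intermediate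
13 | 3,5-bis(methoxymethoxy)-2-(trimethylsilyl)phenyl N-(tert-butyldimethylsilyl)-N-isopropylcarbamate (formed in the flask) | COCOc1cc(OCOC)c([Si](C)(C)C)c(OC(=O)N(C(C)C)[Si](C)(C)C(C)(C)C)c1 | intermediate
14 | 3,5-bis(methoxymethoxy)-2-(trimethylsilyl)phenyl N-isopropylcarbamate | COCOc1cc(OCOC)c([Si](C)(C)C)c(OC(=O)NC(C)C)c1 | intermediate
15 | 3,5-bis(methoxymethoxy)-2-(trimethylsilyl)phenol (formed in the flask as its amidinium salt) | COCOc1cc(OCOC)c([Si](C)(C)C)c(O)c1 | intermediate
16 | 3,5-bis(methoxymethoxy)-2-(trimethylsilyl)phenyl trifluoromethanesulfonate | COCOc1cc(OCOC)c([Si](C)(C)C)c(OS(=O)(=O)C(F)(F)F)c1 | intermediate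
17 | 3,5-bis(methoxymethoxy)benzyne (formed in the flask) | COCOC1=CC(OCOC)=CC#C1 | intermediate
18 | caesium (S)-3-methoxy-1-[3-(methoxymethoxy)-4-(prenyloxy)phenyl]-3-oxopropan-1-olate (formed in the flask) | CC(C)=CCOc1ccc([C@@H]([O-])CC(=O)OC)cc1OCOC.[Cs+] | intermediate
19 | (S)-5,7-bis(methoxymethoxy)-2-[3-(methoxymethoxy)-4-(prenyloxy)phenyl]chroman-4-one | CC(C)=CCOc1ccc([C@@H]2CC(=O)c3c(OCOC)cc(OCOC)cc3O2)cc1OCOC | intermediate
20 | (S)-2-[4-(prenyloxy)-3-(trimethylsilyloxy)phenyl]-5,7-bis(trimethylsilyloxy)chroman-4-one (formed in the flask) | CC(C)=CCOc1ccc([C@@H]2CC(=O)c3c(O[Si](C)(C)C)cc(O[Si](C)(C)C)cc3O2)cc1O[Si](C)(C)C | intermediate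
21 | monotesone A, (S)-5,7-dihydroxy-2-[3-hydroxy-4-(prenyloxy)phenyl]chroman-4-one | CC(C)=CCOc1ccc([C@@H]2CC(=O)c3c(O)cc(O)cc3O2)cc1O | target

## Step count and least certain steps

Total: 11 steps. Longest linear sequence: 7 steps (steps 1 to 5, 10 and 11, from 1). The ring-A branch (steps 6 to 9, from 8) joins at step 10.

Step 10 (key step, new method). The most likely failure is quenching of the C4a aryl anion by a proton before it reaches the ester; possible sources are the C3 methylene of the substrate through a six-membered transition state, THF, or traces of water. A second failure mode is fragmentation of alkoxide 18 by retro-aldol cleavage or elimination while it waits for the aryne. The fallback uses known reactions only, sets out from 6 and 16 and comes back to the route at 19. The free alcohol 6 is O-arylated by the aryne released from 16 (CsF, MeCN, rt; O–H insertion of an alcohol into an aryne with the same regiochemistry, the aryl anion now being protonated on purpose). This should give methyl (S)-3-[3,5-bis(methoxymethoxy)phenoxy]-3-[3-(methoxymethoxy)-4-(prenyloxy)phenyl]propanoate F1 as the open-chain aryl ether. Saponification of F1 with LiOH (THF–H2O, 0 °C) should give (S)-3-[3,5-bis(methoxymethoxy)phenoxy]-3-[3-(methoxymethoxy)-4-(prenyloxy)phenyl]propanoic acid F2 without touching C2. The acid F2 is then activated as its mixed trifluoroacetic anhydride ((CF3CO)2O, 2,6-di-tert-butylpyridine, CH2Cl2, −20 to 0 °C), and intramolecular Friedel–Crafts acylation of the phloroglucinol-type ring should close ring C. The two positions ortho to O1 are equivalent, so only one product is possible, and it is 19. The cost is two more steps and exposure of the acetals, the prenyl ether and the benzylic ether to an acylating medium, hence the hindered pyridine buffer.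

Step 11. The most likely failure is loss or migration of the prenyl group when the silyl triflate activates the allylic ether oxygen instead of the acetals; opening of ring C during the aqueous stage is the second concern. The fallback carries the ring-B ether as an allyl ether, which tolerates protic acid, and makes the prenyl ether last. It sets out from 1, uses the conditions of steps 1 to 5 and 10, and comes back to the route at 21.

- Allylation of 1 with allyl bromide would give 1-[4-(allyloxy)-3-hydroxyphenyl]ethan-1-one F3 as the mono-ether.
- MOM protection of F3 would give 1-[4-(allyloxy)-3-(methoxymethoxy)phenyl]ethan-1-one F4 as the protected ketone.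
- Claisen condensation of F4 with dimethyl carbonate would give methyl 3-[4-(allyloxy)-3-(methoxymethoxy)phenyl]-3-oxopropanoate F5 as the β-keto ester.
- Transfer hydrogenation of F5 would give methyl (S)-3-[4-(allyloxy)-3-(methoxymethoxy)phenyl]-3-hydroxypropanoate F6 as the carbinol.
- Silylation of F6 would give methyl (S)-3-[4-(allyloxy)-3-(methoxymethoxy)phenyl]-3-(trimethylsilyloxy)propanoate F7 as the annulation substrate.
- Annulation of F7 with 16 would give (S)-2-[4-(allyloxy)-3-(methoxymethoxy)phenyl]-5,7-bis(methoxymethoxy)chroman-4-one F8 as the protected flavanone.
- The acetals of F8 are then removed with HCl in MeOH at 40 °C to give (S)-2-[4-(allyloxy)-3-hydroxyphenyl]-5,7-dihydroxychroman-4-one F9 as the triphenol.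
- Olefin cross-metathesis of F9 with 2-methylbut-2-ene (second-generation Grubbs catalyst, RuCl2(=CHPh)(H2IMes)(PCy3), CH2Cl2, 40 °C) converts the allyl ether into the prenyl ether and gives 21.

Step 8. The most likely failure is lithiation at C4 between the two MOM ethers, or carbamoyl migration (anionic Fries shift) before silylation; either would put silicon in the wrong place or consume the director. The fallback fixes the position with a halogen, sets out from 9 and comes back to the route at 16. Ortho-bromination of 9 (NBS, cat. iPr2NH, CH2Cl2, −78 °C) would give 2-bromo-3,5-bis(methoxymethoxy)phenol F10 after separation from its 4-bromo isomer. O-silylation of F10 (hexamethyldisilazane, THF, reflux) would give [2-bromo-3,5-bis(methoxymethoxy)phenoxy]trimethylsilane F11 as the silyl ether. Treatment of F11 with n-BuLi (THF, −78 °C) effects bromine–lithium exchange and a 1,3 O-to-C silyl shift (retro-Brook rearrangement) to the lithium salt of 15. Triflation in the same flask with PhNTf2 gives 16.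

Step 4. The most likely failure is incomplete facial selectivity with this electron-rich ketone, or partial loss of the acetal in the formate medium on prolonged reaction. The fallback replaces asymmetric catalysis by resolution, sets out from 5 and comes back to the route at 6. Reduction of 5 with NaBH4 (MeOH, 0 °C) would give methyl 3-hydroxy-3-[3-(methoxymethoxy)-4-(prenyloxy)phenyl]propanoate F12 as the racemate. Kinetic resolution of F12 by lipase-catalysed acylation (Burkholderia cepacia lipase, vinyl acetate, tert-butyl methyl ether, 30 °C) should, by the usual preference of this enzyme for secondary aryl carbinols, acylate the R enantiomer. This would give methyl (R)-3-acetoxy-3-[3-(methoxymethoxy)-4-(prenyloxy)phenyl]propanoate F13 as the ester and leave the S alcohol, which is 6, at the cost of half the material.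

## Further compounds

F1 | step 10 | methyl (S)-3-[3,5-bis(methoxymethoxy)phenoxy]-3-[3-(methoxymethoxy)-4-(prenyloxy)phenyl]propanoate | CC(C)=CCOc1ccc([C@@H](Oc2cc(OCOC)cc(OCOC)c2)CC(=O)OC)cc1OCOC
F2 | step 10 | (S)-3-[3,5-bis(methoxymethoxy)phenoxy]-3-[3-(methoxymethoxy)-4-(prenyloxy)phenyl]propanoic acid | CC(C)=CCOc1ccc([C@@H](Oc2cc(OCOC)cc(OCOC)c2)CC(=O)O)cc1OCOC
F3 | step 11 | 1-[4-(allyloxy)-3-hydroxyphenyl]ethan-1-one | C=CCOc1ccc(C(C)=O)cc1O
F4 | step 11 | 1-[4-(allyloxy)-3-(methoxymethoxy)phenyl]ethan-1-one | C=CCOc1ccc(C(C)=O)cc1OCOC
F5 | step 11 | methyl 3-[4-(allyloxy)-3-(methoxymethoxy)phenyl]-3-oxopropanoate | C=CCOc1ccc(C(=O)CC(=O)OC)cc1OCOC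
F6 | step 11 | methyl (S)-3-[4-(allyloxy)-3-(methoxymethoxy)phenyl]-3-hydroxypropanoate | C=CCOc1ccc([C@@H](O)CC(=O)OC)cc1OCOC
F7 | step 11 | methyl (S)-3-[4-(allyloxy)-3-(methoxymethoxy)phenyl]-3-(trimethylsilyloxy)propanoate | C=CCOc1ccc([C@@H](O[Si](C)(C)C)CC(=O)OC)cc1OCOC
F8 | step 11 | (S)-2-[4-(allyloxy)-3-(methoxymethoxy)phenyl]-5,7-bis(methoxymethoxy)chroman-4-one | C=CCOc1ccc([C@@H]2CC(=O)c3c(OCOC)cc(OCOC)cc3O2)cc1OCOC
F9 | step 11 | (S)-2-[4-(allyloxy)-3-hydroxyphenyl]-5,7-dihydroxychroman-4-one | C=CCOc1ccc([C@@H]2CC(=O)c3c(O)cc(O)cc3O2)cc1O
F10 | step 8 | 2-bromo-3,5-bis(methoxymethoxy)phenol | COCOc1cc(O)c(Br)c(OCOC)c1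
F11 | step 8 | [2-bromo-3,5-bis(methoxymethoxy)phenoxy]trimethylsilane | COCOc1cc(O[Si](C)(C)C)c(Br)c(OCOC)c1
F12 | step 4 | methyl 3-hydroxy-3-[3-(methoxymethoxy)-4-(prenyloxy)phenyl]propanoate (racemate) | CC(C)=CCOc1ccc(C(O)CC(=O)OC)cc1OCOC
F13 | step 4 | methyl (R)-3-acetoxy-3-[3-(methoxymethoxy)-4-(prenyloxy)phenyl]propanoate | CC(C)=CCOc1ccc([C@H](OC(C)=O)CC(=O)OC)cc1OCOC
A1 | alternative 1 | 2-hydroxy-4,6-bis(tert-butyldimethylsilyloxy)benzaldehyde | O=Cc1c(O)cc(O[Si](C)(C)C(C)(C)C)cc1O[Si](C)(C)C(C)(C)C
A2 | alternative 1 | 1-(benzyloxy)-2-(tert-butyldimethylsilyloxy)-4-vinylbenzene | C=Cc1ccc(OCc2ccccc2)c(O[Si](C)(C)C(C)(C)C)c1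
A3 | alternative 1 | trimethyl orthoformate | COC(OC)OC
A4 | alternative 1 | (2S,4S)-4'-(benzyloxy)-4-methoxy-5,7,3'-tris(tert-butyldimethylsilyloxy)flavan | c1ccccc1COc1ccc([C@@H]2C[C@H](OC)c3c(O[Si](C)(C)C(C)(C)C)cc(O[Si](C)(C)C(C)(C)C)cc3O2)cc1O[Si](C)(C)C(C)(C)C
A5 | alternative 1 | (S)-4'-(benzyloxy)-5,7,3'-tris(tert-butyldimethylsilyloxy)flavanone | c1ccccc1COc1ccc([C@@H]2CC(=O)c3c(O[Si](C)(C)C(C)(C)C)cc(O[Si](C)(C)C(C)(C)C)cc3O2)cc1O[Si](C)(C)C(C)(C)C
A6 | alternative 2 | 2-iodo-3,5-bis(methoxymethoxy)phenol | COCOc1cc(O)c(I)c(OCOC)c1
A7 | alternative 2 | 1-(benzyloxy)-4-ethynyl-2-(methoxymethoxy)benzene | C#Cc1ccc(OCc2ccccc2)c(OCOC)c1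
A8 | alternative 2 | carbon monoxide | [C-]#[O+]
A9 | alternative 2 | 4'-(benzyloxy)-5,7,3'-tris(methoxymethoxy)flavone | O=c1cc(-c2ccc(OCc3ccccc3)c(OCOC)c2)oc2cc(OCOC)cc(OCOC)c12
A10 | alternative 2 | (S)-4'-(benzyloxy)-5,7,3'-tris(methoxymethoxy)flavanone | c1ccccc1COc1ccc([C@@H]2CC(=O)c3c(OCOC)cc(OCOC)cc3O2)cc1OCOC
A11 | alternative 3 | 3-(tert-butyldimethylsilyloxy)-4-(prenyloxy)benzaldehyde | CC(C)=CCOc1ccc(C=O)cc1O[Si](C)(C)C(C)(C)C
A12 | alternative 3 | (E)-1-methoxy-3-(trimethylsilyloxy)buta-1,3-diene | CO/C=C/C(=C)O[Si](C)(C)C
A13 | alternative 3 | (S)-2-[3-(tert-butyldimethylsilyloxy)-4-(prenyloxy)phenyl]-2,3-dihydro-4H-pyran-4-one | CC(C)=CCOc1ccc([C@@H]2CC(=O)C=CO2)cc1O[Si](C)(C)C(C)(C)C
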